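Readings and results stem from a simulated flask from invented constants, noise included.

The ratio to follow in these flasks is the rate at which Sub leaves by any way other than Prd, divided by the rate at which Prd forms. Dividing one rate by the other removes time, so the ratio speaks of where a flask ends and not of when.

| flask | Sub | Cat | time |
|---|---|---|---|
| Friday's | 0.500 M | 0.00100 M |  |
| Sunday's | 0.500 M | 5.00 × 10⁻⁴ M |  |
| Monday's | 1.00 M | 0.00100 M |  |
| Tuesday's | 0.500 M | 0.00100 M | 520 min |

- Friday's run (time / min: [Prd] / M): 5.2: 0.0607; 12: 0.1200; 26: 0.2152; 58: 0.3205; 130: 0.3786
- Sunday's run (time / min: [Prd] / M): 5.2: 0.0311; 12: 0.0654; 26: 0.1229; 58: 0.2063; 130: 0.2814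
- Monday's run (time / min: [Prd] / M): 5.2: 0.1137; 12: 0.2333; 26: 0.4054; 58: 0.5879; 130: 0.6832

(scatter of a reading: 0.002 M)

- Overall: Sub -> Prd, with Cat as catalyst.
- Constant volume, constant temperature.
- An order is taken over about fifteen percent of the charge, up and down.

- the exponent of [Sub] in the starting rate at the charge of the Friday's run (at the point where two percent of the Sub have become Prd) (one fixed amount of Prd, the same in the runs compared)
- the exponent of [Cat] in the starting rate at the charge of the Friday's run (at the point where two percent of the Sub have become Prd)
- Prd in the Tuesday's run at 520 min, as a share of the Sub charged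

The first readings give the orders in this reckoning. Halving c(Cat) gives an exponent of 0.965, and doubling c(Sub) gives 0.905. Both are read as near one, so Prd forms at kc·c(Sub), with kc a pseudo-first-order constant proportional to c(Cat).

The Sunday's run has the Sub of the Friday's run and half its Cat. At 130 min it has had more Cat-time than the Friday's run at 58 min, yet it holds less Prd, 0.2814 M against 0.3205 M. Some Sub therefore appears to leave on a clock that does not follow Cat.

Treating the ratio as one average value, the Friday's run gives:

kc = 0.0249 min⁻¹, from the first reading and the mean c(Sub) up to it

share at the last reading = 75.7%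

final share φ = 76.8%

w = 1/φ − 1 = 0.302

This w is the loss ratio, Sub lost otherwise per Sub turned to Prd.

If the loss does not depend on Cat, the Sunday's run has a ratio of 0.604, twice the value for the Friday's run. It therefore ends lower, at 62.3% against 76.8%. The same reckoning gives 0.288 M at 130 min, a little above the reading of 0.2814 M.

The Tuesday's run repeats the Friday's charge, and 520 min far exceeds the Sub lifetime of 30.9 min. This reckoning therefore gives 76.8%.

The forecast gives orders of 0.9 and 1 and a higher share of 80.5%, holding that “Friday's conditions at 520 min should therefore sit just above the 130 min value”.

The flask gives 1.0, 1.0 and 77.0%.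

    Cat + Sub → Prd + Cat (24.96 M⁻¹ min⁻¹)
    Sub → Q (0.003822 min⁻¹)
    2 Sub → Z (0.007560 M⁻¹ min⁻¹)

The forecast's three values stand within their margins, and the Tuesday's Prd share means a loss ratio of 0.299, beside the 0.302 reckoned from the Friday's run. The step to Q counts in this loss: taking it away moves the readings by 14 scatter units, root mean square. For the Sunday's run, twice the ratio gives a share of 62.6%, and that run reaches half of its Sub charged as Prd at 88.3 min.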